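**Plan**
1. Retrosynthesis: cut the three benzoate C–O(acyl) bonds, trace the allylic C6–O bond back to a C4–O bond on the same ring face (1,3-shift), then cut the ring bonds C1–C2 and C3–C4.
2. Enabling feature: on the cyclohexene ring, C1 carries a hydroxyl and the exocyclic C7 and is flanked by cis oxygens on C2 and C3. C1/C7 map onto C3 and the lactone carbonyl of 3-hydroxy-2-pyrone 1, and C2/C3 onto the cis-enediol equivalent vinylene carbonate 2.
3. Forward: the only carbocycle is closed in step 1 inside the 2-oxabicyclo[2.2.2]octenone 3; hydride then removes the lactone bridge and the carbonate, and a bis-acetonide leaves only the C4 hydroxyl free.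
4. The oxygen is moved from C4 to C6 by allylic thioether formation (zerovalent palladium, retention) and a sulfoxide–sulfenate shift; the benzoates go on last (C6 first, then C7 and C3).
5. Stereochemistry: C1, C2, C3 and C4 come from the endo, catalyst-controlled cycloaddition; the C6 centre is relayed from C4 by two stereospecific steps.

Key step: step 1

Convention: locants C1–C7 are those of the target (C7 = exocyclic carbon on C1) and are used for every intermediate; β is the ring face that carries C7, α the opposite face.
Catalyst: of the pseudo-enantiomeric quinine- and quinidine-derived catalysts, the one that furnishes the enantiomer drawn for 3 is used.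

**Route**

Step 1
Reactants: 1 3-hydroxy-2H-pyran-2-one; 2 vinylene carbonate
Product: 3 endo cycloadduct (lactone C7(=O)–O–C4 bridging the β face; bridgehead 1α-OH; 2α,3α-cyclic carbonate; C5=C6)
Conditions: 1-[3,5-bis(trifluoromethyl)phenyl]-3-(9-deoxy-epi-quinin-9-yl or 9-deoxy-epi-quinidin-9-yl)thiourea (10 mol %, pseudo-enantiomer giving 3), 2 (5 equiv), t-BuOMe, 25–40 °C
Reagents that add atoms: none
Why: Proposed new method: the quinuclidine nitrogen deprotonates the 3-hydroxyl of 1, and the resulting ammonium pyronate, a diene with a strongly raised HOMO, should add across the C=C of 2 in a concerted suprafacial [4+2] step while the thiourea N–H bonds bind and polarise the carbonate carbonyl (pyrone C3 and C6 become C1 and C4; the new bonds are C1–C2 and C3–C4). The closest known reaction type is the cinchona-base-catalysed asymmetric Diels–Alder reaction of 3-hydroxy-2-pyrones with electron-poor alkenes, which keeps the lactone bridge; vinylene carbonate is a much weaker partner that cannot react by conjugate addition, hence the excess and the hydrogen-bond donor. The one ring that closes, the six-membered carbocycle, is formed by this intermolecular cycloaddition, with the lactone left as the two-atom bridge of a 2-oxabicyclo[2.2.2]octenone. C2 and C3 are cis because the dienophile is a ring-locked cis-alkene, their orientation towards C1 and C4 (carbonate under the new C5=C6 bond, so cis to the C1 hydroxyl and trans to the lactone oxygen on C4) comes from the endo transition state, and the absolute sense of all four centres comes from the chiral ion pair. The step needs endo and enantiofacial selectivity but no regiocontrol because 2 is symmetric: endo approach is favoured by secondary overlap of the carbonate with the diene and by the thiourea hydrogen bond, and the diene face is chosen by the catalyst.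

Step 2
Reactants: 3 endo cycloadduct
Product: 4 pentaol, 1β-(hydroxymethyl)cyclohex-5-ene-1α,2α,3α,4β-tetrol
Conditions: LiAlH4 (3 equiv), THF, 0 → 40 °C; Na2SO4·10H2O quench
Reagents that add atoms: none
Why: Lithium aluminium hydride reduction of esters and carbonates: the strained α-hydroxy lactone should open to the C7 primary alcohol and the 4β-alcohol and the cyclic carbonate to the 2,3-diol (its carbon leaving as methanol), and since no bond to a stereocentre is broken the four centres of 3 are carried over unchanged.

Step 3
Reactants: 4 pentaol
Product: 5 bis-acetonide alcohol (O1/O7 spiro-dioxolane; O2/O3 cis-fused dioxolane; 4β-OH free)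
Conditions: Me2C(OMe)2, CSA (cat.), acetone, 25 °C; Et3N quench
Reagents that add atoms: 2,2-dimethoxypropane, COC(C)(C)OC
Why: Acid-catalysed acetalisation under thermodynamic control: the primary/tertiary 1,2-diol (O7/O1) and the cis-2,3-diol can each close a strain-free dioxolane, whereas the 3,4-diol is trans and an acetal through O1/O2 would leave no strain-free second one, so the bis-acetonide with only the 4β-hydroxyl free should be the sink.

Step 4
Reactants: 5 bis-acetonide alcohol
Product: 6 4β-methyl carbonate of 5
Conditions: ClCO2Me, pyridine, DMAP (cat.), CH2Cl2, 0 °C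
Reagents that add atoms: methyl chloroformate, COC(=O)Cl
Why: Acylation of an alcohol with a chloroformate: the 4β-hydroxyl is the only free one, and the allylic methyl carbonate it gives is the standard leaving group for palladium-catalysed allylic substitution under neutral conditions.

Step 5
Reactants: 6 allylic methyl carbonate
Product: 7 4β-phenylsulfanyl bis-acetonide (C5=C6 kept)
Conditions: Pd(PPh3)4 (5 mol %), PhSH (1.2 equiv), THF, 40 °C
Reagents that add atoms: thiophenol, Sc1ccccc1
Why: Tsuji–Trost allylic substitution with a soft sulfur nucleophile: zerovalent palladium ionises the carbonate with inversion (metal on the α face), the liberated methoxide deprotonates the thiol, and the thiolate attacks anti to the metal at C4, the allyl terminus remote from the quaternary spiro carbon C1, so sulfur should stand β at C4 (net retention) with the alkene unchanged.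

Step 6
Reactants: 7 allylic sulfide
Product: 10 6β-hydroxy bis-acetonide (C4=C5), via allylic sulfoxide 8 (not isolated), via allylic sulfenate 9 (not isolated)
Conditions: mCPBA (1.0 equiv), CH2Cl2, −78 °C; then Et2NH, MeOH, 25 → 40 °C
Reagents that add atoms: 3-chloroperoxybenzoic acid (mCPBA), O=C(OO)c1cccc(Cl)c1
Why: Sulfide oxidation followed by Mislow–Evans rearrangement: the allylic sulfoxide equilibrates by a suprafacial [2,3]-sigmatropic shift with the C6 sulfenate, which the amine thiophile cleaves irreversibly, so oxygen is delivered to C6 on the β face that sulfur occupied at C4 (new C6 centre cis to C7) and the alkene moves to C4=C5.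

Step 7
Reactants: 10 allylic alcohol
Product: 11 6β-benzoate of 10
Conditions: BzCl, DMAP, pyridine, 25 °C
Reagents that add atoms: benzoyl chloride, O=C(Cl)c1ccccc1
Why: DMAP-catalysed acylation of a hindered secondary allylic alcohol with an acid chloride: the 6β-hydroxyl is the only free hydroxyl, so the benzoate can only go to C6.

Step 8
Reactants: 11 bis-acetonide benzoate
Product: 12 6β-benzoyloxy-1β-(hydroxymethyl)cyclohex-4-ene-1α,2α,3α-triol
Conditions: AcOH/H2O (4:1), 50 °C
Reagents that add atoms: none
Why: Acid-catalysed acetal hydrolysis: warm aqueous acetic acid should cleave both isopropylidene groups while benzoate esters and the allylic C–O bonds are stable, freeing the C7, C1, C2 and C3 hydroxyls without touching a stereocentre.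

Step 9
Reactants: 12 tetraol benzoate
Product: 13 target, [(1R,2R,3R,6R)-3,6-bis(benzoyloxy)-1,2-dihydroxycyclohex-4-en-1-yl]methyl benzoate
Conditions: BzCl (2.1 equiv), pyridine, CH2Cl2, −30 → 0 °C
Reagents that add atoms: benzoyl chloride, O=C(Cl)c1ccccc1
Why: Kinetically selective acylation with an acid chloride in pyridine: the primary C7 hydroxyl and the allylic C3 hydroxyl should react first, whereas the C2 hydroxyl (between the fully substituted C1 and the newly acylated C3) and the tertiary C1 hydroxyl are expected to be much slower, so two equivalents at low temperature should stop at the target.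

**Compound list**
1 | 3-hydroxy-2H-pyran-2-one | O=C1OC=CC=C1O | starting material
2 | vinylene carbonate (1,3-dioxol-2-one) | O=C1OC=CO1 | starting material
3 | endo adduct: 4,5,6-trihydroxy-2-oxabicyclo[2.2.2]oct-7-en-3-one 5,6-cyclic carbonate, carbonate syn to C7=C8 (target locants: lactone C7(=O)–O–C4 on the β face, 1α-OH, 2α,3α-carbonate, C5=C6) | O=C1O[C@H]2C=C[C@]1(O)[C@@H]1OC(=O)O[C@@H]12 | intermediate
4 | 1β-(hydroxymethyl)cyclohex-5-ene-1α,2α,3α,4β-tetrol | OC[C@@]1(O)[C@H](O)[C@H](O)[C@@H](O)C=C1 | intermediate
5 | bis-acetonide of 4 with free 4β-OH: 2,2,2′,2′-tetramethyl-7,7a-dihydro-3aH-spiro[1,3-benzodioxole-4,4′-[1,3]dioxolan]-7-ol (spiro-dioxolane through O1/O7, cis-fused dioxolane through O2/O3) | CC1(C)OC[C@@]2(O1)[C@@H]3OC(C)(C)O[C@@H]3[C@@H](O)C=C2 | intermediate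
6 | 4β-methyl carbonate of 5 | CC1(C)OC[C@@]2(O1)[C@@H]3OC(C)(C)O[C@@H]3[C@@H](OC(=O)OC)C=C2 | intermediate
7 | 4β-(phenylsulfanyl) bis-acetonide, C5=C6 | CC1(C)OC[C@@]2(O1)[C@@H]3OC(C)(C)O[C@@H]3[C@@H](Sc4ccccc4)C=C2 | intermediate
8 | 4β-(phenylsulfinyl) bis-acetonide, C5=C6 (both sulfur epimers) | CC1(C)OC[C@@]2(O1)[C@@H]3OC(C)(C)O[C@@H]3[C@@H](S(=O)c4ccccc4)C=C2 | intermediate (not isolated)
9 | 6β-(phenylsulfanyloxy) bis-acetonide (sulfenate ester), C4=C5 | CC1(C)OC[C@@]2(O1)[C@@H]3OC(C)(C)O[C@@H]3C=C[C@H]2OSc4ccccc4 | intermediate (not isolated)
10 | 6β-hydroxy bis-acetonide, C4=C5: 2,2,2′,2′-tetramethyl-5,7a-dihydro-3aH-spiro[1,3-benzodioxole-4,4′-[1,3]dioxolan]-5-ol | CC1(C)OC[C@@]2(O1)[C@@H]3OC(C)(C)O[C@@H]3C=C[C@H]2O | intermediate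
11 | 6β-benzoate of 10 | CC1(C)OC[C@@]2(O1)[C@@H]3OC(C)(C)O[C@@H]3C=C[C@H]2OC(=O)c4ccccc4 | intermediate
12 | 6β-benzoyloxy-1β-(hydroxymethyl)cyclohex-4-ene-1α,2α,3α-triol | OC[C@@]1(O)[C@H](O)[C@H](O)C=C[C@H]1OC(=O)c2ccccc2 | intermediate
13 | [(1R,2R,3R,6R)-3,6-bis(benzoyloxy)-1,2-dihydroxycyclohex-4-en-1-yl]methyl benzoate | O=C(OC[C@@]1(O)[C@H](O)[C@H](OC(=O)c2ccccc2)C=C[C@H]1OC(=O)c1ccccc1)c1ccccc1 | target

**Step count and risks**
Total: 9 steps. Longest linear sequence: 9 steps (1 and 2 to 13).

Steps most likely to fail:

1. Step 1 (proposed new method). The pyronate may not engage the weakly electrophilic alkene at a useful rate, the base may instead decompose the dienophile by acyl transfer to the pyronate oxygen, or endo and facial discrimination may be poor. Fallback, from 1 and 2, rejoining at 4: 1 is acylated with (1S)-camphanic chloride (pyridine, CH2Cl2, 0 °C) to 2-oxo-2H-pyran-3-yl camphanate F1. Uncatalysed cycloaddition of F1 with 2 under high pressure (CH2Cl2, 10–12 kbar, 40 °C) should give the endo adducts as two diastereomers; high-pressure addition of weakly activated alkenes to 2-pyrones with retention of the CO2 bridge, and cycloaddition of vinylene carbonate to cyclic dienes, are both established. The diastereomers are separated by crystallisation or chromatography, and the one with the configuration of 3, adduct camphanate F2, is reduced with LiAlH4 as in step 2. This cleaves auxiliary, lactone and carbonate together and gives 4.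

2. Step 5. Thiolate attack may be divided between the two allyl termini, ionisation on the face cis to the neighbouring acetonide oxygen may be slow, and the thiol may deactivate the catalyst. Attack at C6 would not be lost, because step 6 would convert that isomer back into 5. Fallback, from 5, rejoining at 10: hydroxyl-directed (Henbest) epoxidation with mCPBA (CH2Cl2, 0 °C) should give the cis-5β,6β-epoxy alcohol F3. Mesylation (MsCl, Et3N, CH2Cl2, 0 °C) gives the epoxy mesylate F4. Dissolving-metal reduction (Na, liquid NH3, THF, −78 °C) cleaves the C4–O bond and opens the epoxide from C5, giving 10 with the C6 oxygen in the β orientation of the epoxide.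

3. Step 9. Over-acylation at C2 or base-induced benzoyl migration between O3 and O2 would erode the regioselectivity. Fallback, from 12, rejoining at 13: BzCl (1.05 equiv, pyridine, CH2Cl2, −40 °C) acylates only the primary hydroxyl and gives the 6,7-dibenzoate triol F5. Regioselective monoacylation of its cis-2,3-diol under borinic acid catalysis (2-aminoethyl diphenylborinate 10 mol %, BzCl, i-Pr2NEt, MeCN, 25 °C) activates the more accessible oxygen of a cis-1,2-diol through a cyclic borinate and should place the last benzoate on O3, giving 13.

Further compounds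
F1 | step 1 | 2-oxo-2H-pyran-3-yl (1S,4R)-camphanate | O=C(OC1=CC=COC1=O)[C@@]23CC[C@@](C)(C(=O)O2)C3(C)C
F2 | step 1 | (1S,4R)-camphanate ester of the bridgehead hydroxyl of 3 | O=C1O[C@H]2C=C[C@]1(OC(=O)[C@@]34CC[C@@](C)(C(=O)O3)C4(C)C)[C@@H]1OC(=O)O[C@@H]12
F3 | step 5 | 5β,6β-epoxide of 5 (4β-OH free) | CC1(C)OC[C@@]2(O1)[C@@H]3OC(C)(C)O[C@@H]3[C@@H](O)[C@H]4O[C@@H]24
F4 | step 5 | 4-O-methanesulfonate of F3 | CC1(C)OC[C@@]2(O1)[C@@H]3OC(C)(C)O[C@@H]3[C@@H](OS(C)(=O)=O)[C@H]4O[C@@H]24
F5 | step 9 | 6β-benzoyloxy-1β-(benzoyloxymethyl)cyclohex-4-ene-1α,2α,3α-triol | O=C(OC[C@@]1(O)[C@H](O)[C@H](O)C=C[C@H]1OC(=O)c1ccccc1)c1ccccc1
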